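At early times J falls at nearly the same pace in both earlier runs: at 1.50 h it stands at 83.3% in the north-east run and 81.5% in the north-west run, although the north-west run holds 1.50 times the L.

| setting | north-east | north-west | flask |
|---|---|---|---|
| J | 0.10 M | 0.10 M | 0.10 M |
| L | 0.10 M | 0.15 M | 0.200 M |
| remark | run made earlier | run made earlier |  |
| time |  |  | 10 h |

| run | time / h | J / % | G / % |
|---|---|---|---|
| north-east | 0.333 | 97.0 | 0.9 |
| north-east | 1.00 | 88.6 | 2.6 |
| north-east | 1.50 | 83.3 | 2.6 |
| north-east | 2.50 | 74.7 | 3.5 |
| north-east | 4.00 | 62.5 | 5.7 |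
| north-east | 5.00 | 54.9 | 5.1 |
| north-east | 6.00 | 50.3 | 5.7 |
| north-west | 0.833 | 89.2 | 3.6 |
| north-west | 1.50 | 81.5 | 4.4 |
| north-west | 2.50 | 70.5 | 6.7 |
| north-west | 3.00 | 67.7 | 6.8 |
| north-west | 4.00 | 58.8 | 7.4 |
| north-west | 5.00 | 52.7 | 7.4 |
| north-west | 6.00 | 46.1 | 6.6 |

(scatter of a reading: 0.5 percentage points)

- share of the J used up at 10 h
- G at 10 h, in percent of the J charged
- E at 10 h, in percent of the J charged
- X at 10 h, in percent of the J charged



1. A first-order loss constant is minus the logarithm of the fraction of J left, divided by the time. The last readings give 0.115 h⁻¹ for the north-east run and 0.129 h⁻¹ for the north-west run.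

2. The scale needs a zero. A loss indifferent to L has order zero in L, and a loss proportional to L has order one. The apparent order in L is the logarithm of the ratio of the constants over the logarithm of the ratio of the L charges: 0.295. This lies nearer zero than one.

3. My own reckoning scales the constant with this order to 0.140 h⁻¹ at the flask's L. That is a half-life of 4.93 h and a conversion of 75.5% at 10 h. E and X were not read in either run.

4. The forecast gives conversion 76.5%, which is 1 percentage point above mine, with G 5%, E 27% and X 44%. For the split it says: “I guess E is G's follow-on product and X the direct side product”.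

5. The flask gives conversion 74.5%, G 7.90%, E 52.2% and X 14.3%. E stands above the forecast's range, and X below it.

    J ⇌ D (K = 0.00590, k = 0.260 h⁻¹)
    D ⇌ Z (K = 1.10, k = 42.0 h⁻¹)
    L + D → G (k = 92.0 M⁻¹ h⁻¹)
    L + Z → E (k = 1200 M⁻¹ h⁻¹)
    G ⇌ X (K = 12.0, k = 0.200 h⁻¹)

At 10 h the flask is 2.03 half-lives along by the carried order, which leaves 24.7% of its J by reckoning; the flask holds 26% of its J and has not come to rest. The same order gives 65.8% conversion for the neighbour with 0.080 M of L, which reaches 62.1% with 23% of its own L left. Ten times the time takes the flask's conversion to >99.9% and its L to 50.0%, while G falls to 2.18%, E rises to 71.7% and X to 26.2%.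

Readings and results are simulated on assumed constants; the scatter is artificial.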